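(The data come from a simulation on assumed constants.)

Count the free monomer in and out of the larch run, then see how far that count can be carried to the asked time.

| setting | larch | flask |
|---|---|---|
| free monomer | 2 M (fed, over 25 h) | 2.0 M (fed, over 25 h) |
| transfer agent | 0.60 M | 0.600 M |
| initiator | 1 mol% | 1 mol% |
| remark | the very flask that is asked about, followed so far; the fed solution adds 0.25 times the starting volume | the fed solution adds 0.25 times the starting volume |
| time |  | 3.0 d |

larch run (percent of the free monomer charged)

| time / h | monomer in chains / % | free monomer / % |
|---|---|---|
| 2.50 | 0.2 | 9.9 |
| 5.00 | 2.3 | 18.3 |
| 8.00 | 5.0 | 26.9 |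
| 10.0 | 8.3 | 30.9 |
| 12.0 | 11.8 | 36.8 |
| 15.0 | 16.1 | 43.8 |

(scatter of a reading: 0.3 percentage points)

- average number of monomer units in a chain (chains begun, living or dead) at 3.0 d
- part of the free monomer that has reacted at 3.0 d

- every charge counts on the volume at the start, and the solution that is fed holds the whole dose
- the average divides the monomer in chains by the number of chains begun, living and dead together
- the earlier runs do not show the number of chains; that part of a forecast is a guess
- percentages count the whole charge, also what has not yet gone in

The ledger of free monomer in the larch run at 15.0 h reads:

fed so far: 60.0% of the charge
in chains: 16.1%
still free: 43.8%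

The last two entries sum to 59.9%, so the books close. Replacing the free-monomer curve by its mean between 8.00 h and 15.0 h gives a growth figure, an average read from the larch run over that stretch of hours:

growth figure = gain in chains / (mean free monomer × hours) = 0.0449 h⁻¹

Run with the feed, this figure puts free monomer at 43.7% at 15.0 h, against the reading of 43.8%, so up to that time the mean costs little. Held to 3.0 d, it leaves 7.30% free, so this reckoning says 92.7% reacted, if growth never fades.

The readings do not show the chains, so their number is a guess: here, one chain per initiator. The quantity to carry is then the units per initiator, free monomer charged over initiator charged, 100: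

average chain = units per initiator × part reacted = 92.7

The forecast differs from this reckoning, with 2.9 (2.5 to 5) and 87% (74% to 94%), its chains counted on the transfer agent, “higher if transfer is sluggish”.

In the flask the monomer in chains averages 34.3 units, with 34.7% of the free monomer reacted.

    free monomer + initiator → living end + monomer in chains (k = 1.00 M⁻¹ h⁻¹)
    free monomer + living end → monomer in chains + living end, rate k2*[living end]*[free monomer] (k = 4.00 M⁻¹ h⁻¹)
    living end + transfer agent → dead chain (kL = 0.100 M⁻¹ h⁻¹)
    living end + monomer in chains → dead end (k = 0.130 M⁻¹ h⁻¹)

Growth did not hold on in this flask: free monomer stands at 65.3% at 3.00 d and at 65.3% at 30.0 d, while initiator is down to 0% of its charge, less than the free monomer left. The units per initiator still serve here, since 100 times the part reacted gives 34.7. The neighbour charged with 4 mol% of initiator has 25.0 units per initiator, and with 60.5% reacted that gives 15.1, where that flask stands at 14.6.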